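Ring B, the acetylenic cyclohexene (C1'–C6'), is cut across C3'–C4' and C1'–C6' into two C5 isoprenoid halves. A one-pot Wittig olefination/6π-electrocyclisation joins a prenyl ylide to ethyl 3-methyl-4-oxocrotonate: the olefination makes C3'=C4', the disrotatory closure of the Z-triene makes C1'–C6', and both triene isomers funnel into one achiral dienoate. The step exploits the 2,6,6-trimethylcyclohexa-1,3-diene retron hidden in ring B; its extra C3'=C4' alkene is later hydrated by asymmetric hydroboration, which sets C3', and the ester becomes the C7'≡C8' alkyne. Ring A comes from ketoisophorone; the polyene is assembled C15 + C10 + C15 by Wittig couplings.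

Key step: step 1

Remark: carotenoid locants are used (unprimed for the 3,6-dihydroxy half with ring A, primed for the acetylenic half with ring B); the target is the all-E (3S,6R,3'R) triol, and (E)-3-iodobut-2-en-1-ol is taken as a purchasable building block.

**Ring B half**

Step 1
Reactants: 1 (3-methylbut-2-en-1-yl)triphenylphosphonium bromide; 2 ethyl (2E)-3-methyl-4-oxobut-2-enoate
Product: 6 ethyl 2,6,6-trimethylcyclohexa-1,3-diene-1-carboxylate (ethyl safranate), via (2E,4E)-trienoate 3 (not isolated), via (2E,4Z)-trienoate 4 (not isolated), via 2,4-dienoate 5 (not isolated)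
Conditions: NaN(SiMe3)2 (1.05 equiv), THF–toluene, −78 → 20 °C; then I2 (2 mol %), 140 °C, sealed vessel, dilute; then DBU (20 mol %), 80 °C
Reagents that add atoms: none
Why: The ylide from 1 olefinates aldehyde 2 (Wittig reaction) and so makes C3'=C4' as a 4E/4Z mixture (3 and 4), and iodine-catalysed E/Z equilibration at 140 °C feeds the 4Z isomer 4, whose hexatriene C1'=C2'–C3'=C4'–C5'=C6' closes the C1'–C6' bond by thermal disrotatory 6π-electrocyclisation to 5. The closest known reaction types are one-pot Wittig/6π-electrocyclisation sequences and the thermal ring closure of allo-ocimene-type trienes that carry a gem-dimethyl terminus. Ring B is closed in a pericyclic six-electron mode in which all six ring atoms are the triene carbons, not by an ionic exo or endo closure. The only stereocentre formed (C6' of 5) is erased when DBU moves the diene into conjugation with the ester, so no stereocontrol is needed here. The step needs the Z geometry at C3'=C4' and an inward hydrogen at C6': the first is secured dynamically, because only 4 is drained while 3 and 4 interconvert, and the second by the fixed E geometry of 2.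

Step 2
Reactants: 6 ethyl 2,6,6-trimethylcyclohexa-1,3-diene-1-carboxylate
Product: 7 (2,6,6-trimethylcyclohexa-1,3-dien-1-yl)methanol (safranol)
Conditions: i-Bu2AlH (2.5 equiv), CH2Cl2, −78 → 0 °C; aq. KNaC4H4O6
Reagents that add atoms: none
Why: 1,2-Reduction of the hindered dienoate by i-Bu2AlH should give the dienyl carbinol and make the diene electronically neutral, so that the next hydroboration is ruled by sterics; no stereocentre is involved.

Step 3
Reactants: 7 (2,6,6-trimethylcyclohexa-1,3-dien-1-yl)methanol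
Product: 9 (1R)-4-(hydroxymethyl)-3,5,5-trimethylcyclohex-3-en-1-ol, via bis-boryl adduct 8 (not isolated)
Conditions: (+)-Ipc2BH (from (−)-α-pinene, 2.2 equiv), THF, −25 → 0 °C; then 3 M NaOH, 30% H2O2, 0 → 40 °C
Reagents that add atoms: hydrogen peroxide, OO
Why: Reagent-controlled asymmetric hydroboration–oxidation (Brown) of the cis-disubstituted C3'=C4' alkene: the first equivalent is taken up by the hydroxyl as the borinate, boron then enters the diene terminus C3' (the tetrasubstituted C5'=C6' alkene is inert to this borane), and syn addition followed by oxidation with retention should give the 3'R alcohol, the sense that the cis-alkene model predicts for the reagent from (−)-α-pinene.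

Step 4
Reactants: 9 (1R)-4-(hydroxymethyl)-3,5,5-trimethylcyclohex-3-en-1-ol
Product: 10 (4R)-4-hydroxy-2,6,6-trimethylcyclohex-1-ene-1-carbaldehyde
Conditions: activated MnO2 (15 equiv), CH2Cl2, 20 °C
Reagents that add atoms: none
Why: MnO2 oxidises only the primary allylic alcohol, while the secondary C3' hydroxyl is homoallylic and should be left, so C3' is untouched.

Step 5
Reactants: 10 (4R)-4-hydroxy-2,6,6-trimethylcyclohex-1-ene-1-carbaldehyde
Product: 11 (1R)-4-ethynyl-3,5,5-trimethylcyclohex-3-en-1-ol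
Conditions: Me3SiCHN2 (2.3 equiv), n-BuLi (2.3 equiv), THF, −78 °C; then 10, −78 → 20 °C
Reagents that add atoms: (trimethylsilyl)diazomethane, C[Si](C)(C)C=[N+]=[N-]
Why: Colvin homologation: the lithiated diazomethane adds to the aldehyde, Peterson elimination and loss of N2 give an alkylidene carbene, and its 1,2-hydrogen shift should give the C7'≡C8' alkyne; one equivalent is held by the alkoxide.

Step 6
Reactants: 11 (1R)-4-ethynyl-3,5,5-trimethylcyclohex-3-en-1-ol; 12 (2E)-3-iodobut-2-en-1-ol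
Product: 13 (1R)-4-[(3E)-5-hydroxy-3-methylpent-3-en-1-yn-1-yl]-3,5,5-trimethylcyclohex-3-en-1-ol
Conditions: Pd(PPh3)4 (3 mol %), CuI (6 mol %), i-Pr2NH, THF, 20 °C
Reagents that add atoms: none
Why: Sonogashira coupling proceeds with retention at the vinyl iodide, so the C9'=C10' bond should be E.

Step 7
Reactants: 13 (1R)-4-[(3E)-5-hydroxy-3-methylpent-3-en-1-yn-1-yl]-3,5,5-trimethylcyclohex-3-en-1-ol
Product: 14 {(2E)-5-[(4R)-4-hydroxy-2,6,6-trimethylcyclohex-1-en-1-yl]-3-methylpent-2-en-4-yn-1-yl}triphenylphosphonium bromide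
Conditions: PPh3·HBr (1.05 equiv), MeOH, 20 °C
Reagents that add atoms: triphenylphosphine hydrobromide, Br.c1ccc(cc1)P(c1ccccc1)c1ccccc1
Why: Phosphonium salt formation from a primary allylic alcohol with PPh3·HBr, the standard entry to carotenoid C15 salts; the homoallylic ring hydroxyl should not ionise.

Step 8
Reactants: 14 the C15 phosphonium bromide; 15 (2E,4E,6E)-2,7-dimethylocta-2,4,6-trienedial
Product: 16 (2E,4E,6E,8E,10E)-13-[(4R)-4-hydroxy-2,6,6-trimethylcyclohex-1-en-1-yl]-2,7,11-trimethyltrideca-2,4,6,8,10-pentaen-12-ynal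
Conditions: 15 (3 equiv), NaOMe (1.1 equiv), CH2Cl2–MeOH, 0 → 20 °C; then heptane, 80 °C
Reagents that add atoms: none
Why: Wittig olefination with excess dial should give the mono-adduct, and the hindered 11'Z isomer of the new C11'=C12' bond is equilibrated to E on warming.

Step 9
Reactants: 16 the C25 aldehyde
Product: 17 (2E,4E,6E,8E,10E)-13-[(4R)-4-hydroxy-2,6,6-trimethylcyclohex-1-en-1-yl]-2,7,11-trimethyltrideca-2,4,6,8,10-pentaen-12-yn-1-ol
Conditions: NaBH4, EtOH–THF, 0 °C
Reagents that add atoms: none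
Why: 1,2-Reduction of the polyenal by NaBH4 leaves the polyene and the alkyne untouched.

Step 10
Reactants: 17 the C25 alcohol
Product: 18 {(2E,4E,6E,8E,10E)-13-[(4R)-4-hydroxy-2,6,6-trimethylcyclohex-1-en-1-yl]-2,7,11-trimethyltrideca-2,4,6,8,10-pentaen-12-yn-1-yl}triphenylphosphonium bromide
Conditions: PPh3·HBr (1.05 equiv), MeOH–CH2Cl2, 0 → 20 °C
Reagents that add atoms: triphenylphosphine hydrobromide, Br.c1ccc(cc1)P(c1ccccc1)c1ccccc1
Why: Phosphonium salt formation from the polyenylic alcohol through the delocalised allylic cation, which PPh3 should capture at the primary terminus as in apocarotenol chemistry.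

**Ring A half**

Step 11
Reactants: 19 2,6,6-trimethylcyclohex-2-ene-1,4-dione (ketoisophorone)
Product: 20 (4R)-4-hydroxy-2,6,6-trimethylcyclohex-2-en-1-one
Conditions: RuCl[(R,R)-TsDPEN](p-cymene) (0.5 mol %), i-PrOH, 25 °C
Reagents that add atoms: none
Why: Noyori asymmetric transfer hydrogenation reduces the less hindered C4 ketone (the C1 ketone lies between the quaternary carbon and the methyl-bearing alkene carbon), and with the alkenyl carbon in the aryl role of the CH/π model the (R,R) ligand should give the 4R alcohol.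

Step 12
Reactants: 20 (4R)-4-hydroxy-2,6,6-trimethylcyclohex-2-en-1-one; 21 (2E)-3-methylpent-2-en-4-yn-1-ol
Product: 22 (1R,4R)-1-[(3E)-5-hydroxy-3-methylpent-3-en-1-yn-1-yl]-2,6,6-trimethylcyclohex-2-ene-1,4-diol
Conditions: 21 (3 equiv), n-BuLi (6 equiv), THF, −78 → 0 °C; then 20, −78 → 0 °C; aq. NH4Cl
Reagents that add atoms: none
Why: 1,2-Addition of the lithium acetylide (dianion of 21) to the enone carbonyl; in the sofa conformer with a pseudo-equatorial C4–OLi group the nucleophile should enter anti to the pseudo-axial C6 methyl, that is cis to the C4 oxygen, which sets the tertiary carbinol (carotenoid C6, R).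

Step 13
Reactants: 22 the acetylenic triol
Product: 23 (1R,4R)-1-[(1E,3E)-5-hydroxy-3-methylpenta-1,3-dien-1-yl]-2,6,6-trimethylcyclohex-2-ene-1,4-diol
Conditions: NaAlH2(OCH2CH2OMe)2 (4 equiv), THF, 0 → 20 °C; aq. KNaC4H4O6
Reagents that add atoms: none
Why: Alkoxide-directed trans-hydroalumination of the propargylic alkyne should give the 7E alkene and leave the trisubstituted alkene and both stereocentres unchanged.

Step 14
Reactants: 23 the dienyl triol
Product: 24 (2E,4E)-5-[(1R,4R)-1,4-dihydroxy-2,6,6-trimethylcyclohex-2-en-1-yl]-3-methylpenta-2,4-dienal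
Conditions: TEMPO (10 mol %), PhI(OAc)2 (1.1 equiv), CH2Cl2, 0 → 20 °C
Reagents that add atoms: none
Why: The TEMPO/PhI(OAc)2 oxidation is selective for the primary allylic alcohol over the secondary ring alcohol and cannot touch the tertiary one.

Step 15
Reactants: 24 the C15 dihydroxy aldehyde
Product: 25 (1S,4R)-4-hydroxy-4-[(1E,3E)-3-methyl-5-oxopenta-1,3-dien-1-yl]-3,5,5-trimethylcyclohex-2-en-1-yl 4-nitrobenzoate
Conditions: PPh3, i-PrO2CN=NCO2i-Pr, 4-O2NC6H4CO2H (1.5 equiv each), toluene, 0 → 20 °C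
Reagents that add atoms: 4-nitrobenzoic acid, OC(=O)c1ccc(cc1)[N+](=O)[O-]
Why: Mitsunobu esterification inverts the secondary allylic carbinol (SN2) to the 3S configuration, which places the C3 oxygen cis to the C6 hydroxyl; the tertiary alcohol does not react and the ester masks C3.

**Coupling**

Step 16
Reactants: 18 the C25 phosphonium bromide; 25 the C15 aldehyde ester
Product: 27 the target, all-E (3S,6R,3'R) triol, via C40 4-nitrobenzoate 26 (not isolated)
Conditions: NaOMe (3 equiv), CH2Cl2–MeOH, 0 → 20 °C, dark, argon; then EtOAc, 50 °C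
Reagents that add atoms: none
Why: Wittig olefination forms C11=C12, excess methoxide then removes the 4-nitrobenzoate by transesterification without touching a stereocentre, and brief warming should equilibrate the hindered 11Z isomer to all-E.

**Compound list**

1 | (3-methylbut-2-en-1-yl)triphenylphosphonium bromide | CC(C)=CC[P+](c1ccccc1)(c1ccccc1)c1ccccc1.[Br-] | starting material
2 | ethyl (2E)-3-methyl-4-oxobut-2-enoate | CCOC(=O)/C=C(\C)C=O | starting material
3 | ethyl (2E,4E)-3,7-dimethylocta-2,4,6-trienoate | CCOC(=O)/C=C(\C)/C=C/C=C(C)C | intermediate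
4 | ethyl (2E,4Z)-3,7-dimethylocta-2,4,6-trienoate | CCOC(=O)/C=C(\C)/C=C\C=C(C)C | intermediate
5 | ethyl 2,6,6-trimethylcyclohexa-2,4-diene-1-carboxylate (racemic) | CCOC(=O)C1C(C)=CC=CC1(C)C | intermediate
6 | ethyl 2,6,6-trimethylcyclohexa-1,3-diene-1-carboxylate | CCOC(=O)C1=C(C)C=CCC1(C)C | intermediate
7 | (2,6,6-trimethylcyclohexa-1,3-dien-1-yl)methanol | OCC1=C(C)C=CCC1(C)C | intermediate
8 | [(4R)-4-(diisopinocampheylboryl)-2,6,6-trimethylcyclohex-1-en-1-yl]methyl diisopinocampheylborinate | C1(COB([C@H]2C[C@H]3C[C@@H]([C@@H]2C)C3(C)C)[C@H]2C[C@H]3C[C@@H]([C@@H]2C)C3(C)C)=C(C)C[C@@H](B([C@H]2C[C@H]3C[C@@H]([C@@H]2C)C3(C)C)[C@H]2C[C@H]3C[C@@H]([C@@H]2C)C3(C)C)CC1(C)C | intermediate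
9 | (1R)-4-(hydroxymethyl)-3,5,5-trimethylcyclohex-3-en-1-ol | OCC1=C(C)C[C@@H](O)CC1(C)C | intermediate
10 | (4R)-4-hydroxy-2,6,6-trimethylcyclohex-1-ene-1-carbaldehyde | O=CC1=C(C)C[C@@H](O)CC1(C)C | intermediate
11 | (1R)-4-ethynyl-3,5,5-trimethylcyclohex-3-en-1-ol | C#CC1=C(C)C[C@@H](O)CC1(C)C | intermediate
12 | (2E)-3-iodobut-2-en-1-ol | C/C(I)=C\CO | starting material
13 | (1R)-4-[(3E)-5-hydroxy-3-methylpent-3-en-1-yn-1-yl]-3,5,5-trimethylcyclohex-3-en-1-ol | OC/C=C(\C)C#CC1=C(C)C[C@@H](O)CC1(C)C | intermediate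
14 | {(2E)-5-[(4R)-4-hydroxy-2,6,6-trimethylcyclohex-1-en-1-yl]-3-methylpent-2-en-4-yn-1-yl}triphenylphosphonium bromide | [Br-].c1ccccc1[P+](c1ccccc1)(c1ccccc1)C/C=C(\C)C#CC1=C(C)C[C@@H](O)CC1(C)C | intermediate
15 | (2E,4E,6E)-2,7-dimethylocta-2,4,6-trienedial | O=C/C(C)=C/C=C/C=C(C)/C=O | starting material
16 | (2E,4E,6E,8E,10E)-13-[(4R)-4-hydroxy-2,6,6-trimethylcyclohex-1-en-1-yl]-2,7,11-trimethyltrideca-2,4,6,8,10-pentaen-12-ynal | O=C/C(C)=C/C=C/C=C(C)/C=C/C=C(\C)C#CC1=C(C)C[C@@H](O)CC1(C)C | intermediate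
17 | (2E,4E,6E,8E,10E)-13-[(4R)-4-hydroxy-2,6,6-trimethylcyclohex-1-en-1-yl]-2,7,11-trimethyltrideca-2,4,6,8,10-pentaen-12-yn-1-ol | OC/C(C)=C/C=C/C=C(C)/C=C/C=C(\C)C#CC1=C(C)C[C@@H](O)CC1(C)C | intermediate
18 | {(2E,4E,6E,8E,10E)-13-[(4R)-4-hydroxy-2,6,6-trimethylcyclohex-1-en-1-yl]-2,7,11-trimethyltrideca-2,4,6,8,10-pentaen-12-yn-1-yl}triphenylphosphonium bromide | [Br-].c1ccccc1[P+](c1ccccc1)(c1ccccc1)C/C(C)=C/C=C/C=C(C)/C=C/C=C(\C)C#CC1=C(C)C[C@@H](O)CC1(C)C | intermediate
19 | 2,6,6-trimethylcyclohex-2-ene-1,4-dione | CC1=CC(=O)CC(C)(C)C1=O | starting material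
20 | (4R)-4-hydroxy-2,6,6-trimethylcyclohex-2-en-1-one | CC1=C[C@H](O)CC(C)(C)C1=O | intermediate
21 | (2E)-3-methylpent-2-en-4-yn-1-ol | C#C/C(C)=C/CO | starting material
22 | (1R,4R)-1-[(3E)-5-hydroxy-3-methylpent-3-en-1-yn-1-yl]-2,6,6-trimethylcyclohex-2-ene-1,4-diol | CC1=C[C@H](O)CC(C)(C)[C@]1(O)C#C/C(C)=C/CO | intermediate
23 | (1R,4R)-1-[(1E,3E)-5-hydroxy-3-methylpenta-1,3-dien-1-yl]-2,6,6-trimethylcyclohex-2-ene-1,4-diol | CC1=C[C@H](O)CC(C)(C)[C@]1(O)/C=C/C(C)=C/CO | intermediate
24 | (2E,4E)-5-[(1R,4R)-1,4-dihydroxy-2,6,6-trimethylcyclohex-2-en-1-yl]-3-methylpenta-2,4-dienal | CC1=C[C@H](O)CC(C)(C)[C@]1(O)/C=C/C(C)=C/C=O | intermediate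
25 | (1S,4R)-4-hydroxy-4-[(1E,3E)-3-methyl-5-oxopenta-1,3-dien-1-yl]-3,5,5-trimethylcyclohex-2-en-1-yl 4-nitrobenzoate | CC1=C[C@@H](OC(=O)c2ccc(cc2)[N+](=O)[O-])CC(C)(C)[C@]1(O)/C=C/C(C)=C/C=O | intermediate
26 | 3-O-(4-nitrobenzoyl) derivative of the target (all-E, 3S,6R,3'R) | CC1=C[C@@H](OC(=O)c2ccc(cc2)[N+](=O)[O-])CC(C)(C)[C@]1(O)/C=C/C(C)=C/C=C/C(C)=C/C=C/C=C(C)/C=C/C=C(\C)C#CC1=C(C)C[C@@H](O)CC1(C)C | intermediate
27 | target, all-E (3S,6R,3'R) triol | CC1=C[C@@H](O)CC(C)(C)[C@]1(O)/C=C/C(C)=C/C=C/C(C)=C/C=C/C=C(C)/C=C/C=C(\C)C#CC1=C(C)C[C@@H](O)CC1(C)C | target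

**Step count and risks**

Total step count: 16. Longest linear sequence: 11 (steps 1 to 10, then step 16).

The three steps most likely to fail:

1. Step 1. The thermal stage may be too slow to compete. Ring closure at the gem-dimethyl terminus needs about 140 °C, and at that temperature reversible [1,7]-hydrogen shifts, slow return of the 4E triene to the 4Z manifold and cycloaddition of the trienoate can drain material. Fallback: the Z triene is made on purpose through an alkyne. Setting out from 2, Ohira–Bestmann homologation (dimethyl (1-diazo-2-oxopropyl)phosphonate, K2CO3, EtOH) should give ethyl (2E)-3-methylpent-2-en-4-ynoate F1. Sonogashira coupling with 1-bromo-2-methylprop-1-ene (Pd(PPh3)4, CuI, Et2NH) should give ethyl (2E)-3,7-dimethylocta-2,6-dien-4-ynoate F2. Semi-hydrogenation (H2, Pd/CaCO3 poisoned with Pb(OAc)2, quinoline) should give the 4Z triene alone, which is compound 4; heating and DBU as in step 1 then lead to 6. In this fallback the two ring bonds are made in separate operations.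

2. Step 3. Regio- or face selectivity of the hydroboration may erode, because the first equivalent of borane turns the hydroxyl into a bulky borinate next to the diene: boron may be delivered to C4', or the alkene faces may be poorly discriminated. If the sense of induction is opposite to the model, the borane from (+)-α-pinene is used instead. Fallback: the hydroxyl is taken out of play. Setting out from 7, silylation (t-BuMe2SiCl, imidazole, DMF) should give tert-butyl(dimethyl)[(2,6,6-trimethylcyclohexa-1,3-dien-1-yl)methoxy]silane F3. Hydroboration–oxidation with (+)-Ipc2BH (1.2 equiv) should give (1R)-4-{[tert-butyl(dimethyl)silyl]oxymethyl}-3,5,5-trimethylcyclohex-3-en-1-ol F4, and Bu4NF in THF returns diol 9.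

3. Step 12. The acetylide may attack with low or reversed facial preference. Fallback for attack trans to the C4 oxygen: the antipodal alcohol is used and no inversion is needed. Setting out from 19, transfer hydrogenation with RuCl[(S,S)-TsDPEN](p-cymene) should give (4S)-4-hydroxy-2,6,6-trimethylcyclohex-2-en-1-one F5. The dianion of 21 would then give the cis-1,4-diol (1R,4S)-1-[(3E)-5-hydroxy-3-methylpent-3-en-1-yn-1-yl]-2,6,6-trimethylcyclohex-2-ene-1,4-diol F6. Reduction as in step 13 gives (1R,4S)-1-[(1E,3E)-5-hydroxy-3-methylpenta-1,3-dien-1-yl]-2,6,6-trimethylcyclohex-2-ene-1,4-diol F7, and oxidation as in step 14 gives (2E,4E)-5-[(1R,4S)-1,4-dihydroxy-2,6,6-trimethylcyclohex-2-en-1-yl]-3-methylpenta-2,4-dienal F8. Acylation with 4-nitrobenzoyl chloride and pyridine (retention) gives 25 directly, so the Mitsunobu step is dropped.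

Further compounds

F1 | step 1 | ethyl (2E)-3-methylpent-2-en-4-ynoate | CCOC(=O)/C=C(\C)C#C
F2 | step 1 | ethyl (2E)-3,7-dimethylocta-2,6-dien-4-ynoate | CCOC(=O)/C=C(\C)C#CC=C(C)C
F3 | step 3 | tert-butyl(dimethyl)[(2,6,6-trimethylcyclohexa-1,3-dien-1-yl)methoxy]silane | CC(C)(C)[Si](C)(C)OCC1=C(C)C=CCC1(C)C
F4 | step 3 | (1R)-4-{[tert-butyl(dimethyl)silyl]oxymethyl}-3,5,5-trimethylcyclohex-3-en-1-ol | CC(C)(C)[Si](C)(C)OCC1=C(C)C[C@@H](O)CC1(C)C
F5 | step 12 | (4S)-4-hydroxy-2,6,6-trimethylcyclohex-2-en-1-one | CC1=C[C@@H](O)CC(C)(C)C1=O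
F6 | step 12 | (1R,4S)-1-[(3E)-5-hydroxy-3-methylpent-3-en-1-yn-1-yl]-2,6,6-trimethylcyclohex-2-ene-1,4-diol | CC1=C[C@@H](O)CC(C)(C)[C@]1(O)C#C/C(C)=C/CO
F7 | step 12 | (1R,4S)-1-[(1E,3E)-5-hydroxy-3-methylpenta-1,3-dien-1-yl]-2,6,6-trimethylcyclohex-2-ene-1,4-diol | CC1=C[C@@H](O)CC(C)(C)[C@]1(O)/C=C/C(C)=C/CO
F8 | step 12 | (2E,4E)-5-[(1R,4S)-1,4-dihydroxy-2,6,6-trimethylcyclohex-2-en-1-yl]-3-methylpenta-2,4-dienal | CC1=C[C@@H](O)CC(C)(C)[C@]1(O)/C=C/C(C)=C/C=O
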